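**Retrosynthetic overview**

- Target 17 is the (3S,5S)-3,5-diol of a 1,7-diarylheptane. The plan rests on the anti pair of carbinols C3–OH and C5–OH across the C4 methylene, between the guaiacyl ring on C1 and the syringyl ring on C7. That pair is what is left when an erythro 3,4-epoxy-5-ol is opened by hydride at C4.
- Disconnections, backwards: the two O–benzyl bonds (hydrogenolysis); C4–H (directed hydride opening of oxirane 15); C3–O and C4–O of the oxirane (titanium/tartrate epoxidation of racemic (E)-allylic alcohol 14 with kinetic resolution); C4–C5 (alkenylzinc from alkyne 6 plus aldehyde 11).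
- Fragments: alkyne 6 from eugenol in four steps, aldehyde 11 from 4-allyl-2,6-dimethoxyphenol in three steps.
- Ring order: both arene rings are bought. The only ring made is the C3–C4 oxirane (step 9), and it is opened again in step 10.

Key step: step 9

Assumption: the heptane chain is numbered from the guaiacyl end (C1) to the syringyl end (C7) throughout. Eugenol and 4-allyl-2,6-dimethoxyphenol are taken as commercial allylphenols. In step 9 the oxidant is the limiting reagent, so that only the fast-reacting enantiomer is consumed.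

**Route**

Step 1
Reactants: 1 eugenol (4-allyl-2-methoxyphenol)
Product: 2 4-allyl-1-benzyloxy-2-methoxybenzene
Conditions: BnBr, K2CO3, DMF, rt
Reagents that add atoms: benzyl bromide, BrCc1ccccc1
Why: Williamson ether synthesis, in which the phenoxide formed by K2CO3 displaces bromide from benzyl bromide (SN2) while the allyl group is left alone by this mild base.

Step 2
Reactants: 2 4-allyl-1-benzyloxy-2-methoxybenzene
Product: 4 3-(4-benzyloxy-3-methoxyphenyl)propan-1-ol, via B-alkyl-9-BBN adduct 3 (not isolated)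
Conditions: 9-BBN, THF, 0 °C to rt; then aq. NaOH, 30% H2O2, 0 °C to rt
Reagents that add atoms: hydrogen peroxide, OO
Why: Hydroboration–oxidation, in which the bulky borane places boron on the terminal alkene carbon and alkaline peroxide replaces boron by hydroxyl, should give the primary alcohol only.

Step 3
Reactants: 4 3-(4-benzyloxy-3-methoxyphenyl)propan-1-ol
Product: 5 3-(4-benzyloxy-3-methoxyphenyl)propanal
Conditions: TEMPO (cat.), PhI(OAc)2, CH2Cl2, rt
Reagents that add atoms: none
Why: Oxoammonium (TEMPO/PhI(OAc)2) oxidation of a primary alcohol should stop at the aldehyde in dry CH2Cl2 and tolerates the benzyl-protected electron-rich arene.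

Step 4
Reactants: 5 3-(4-benzyloxy-3-methoxyphenyl)propanal
Product: 6 1-benzyloxy-4-(but-3-yn-1-yl)-2-methoxybenzene
Conditions: dimethyl (1-diazo-2-oxopropyl)phosphonate, K2CO3, MeOH, 0 °C to rt
Reagents that add atoms: dimethyl (1-diazo-2-oxopropyl)phosphonate (Ohira–Bestmann reagent), COP(=O)(OC)C(=[N+]=[N-])C(C)=O
Why: Ohira–Bestmann (Seyferth–Gilbert) homologation, in which the diazomethylphosphonate anion released by methanolysis adds to the aldehyde and loss of dimethyl phosphate and N2 with a 1,2-hydrogen shift gives the terminal alkyne (the future C4), under conditions mild enough for an enolisable aldehyde.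

Step 5
Reactants: 7 4-allyl-2,6-dimethoxyphenol
Product: 8 5-allyl-2-benzyloxy-1,3-dimethoxybenzene
Conditions: BnBr, K2CO3, DMF, 60 °C
Reagents that add atoms: benzyl bromide, BrCc1ccccc1
Why: Williamson ether synthesis as in step 1, with gentle heating because the phenol is flanked by two methoxy groups.

Step 6
Reactants: 8 5-allyl-2-benzyloxy-1,3-dimethoxybenzene
Product: 10 3-(4-benzyloxy-3,5-dimethoxyphenyl)propan-1-ol, via B-alkyl-9-BBN adduct 9 (not isolated)
Conditions: 9-BBN, THF, 0 °C to rt; then aq. NaOH, 30% H2O2, 0 °C to rt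
Reagents that add atoms: hydrogen peroxide, OO
Why: Hydroboration–oxidation with anti-Markovnikov placement of boron, as in step 2, should deliver the primary alcohol.

Step 7
Reactants: 10 3-(4-benzyloxy-3,5-dimethoxyphenyl)propan-1-ol
Product: 11 3-(4-benzyloxy-3,5-dimethoxyphenyl)propanal
Conditions: TEMPO (cat.), PhI(OAc)2, CH2Cl2, rt
Reagents that add atoms: none
Why: Oxoammonium (TEMPO/PhI(OAc)2) oxidation, as in step 3, should give the aldehyde without over-oxidation.

Step 8
Reactants: 6 1-benzyloxy-4-(but-3-yn-1-yl)-2-methoxybenzene; 11 3-(4-benzyloxy-3,5-dimethoxyphenyl)propanal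
Product: 14 racemic (E)-1-(4-benzyloxy-3-methoxyphenyl)-7-(4-benzyloxy-3,5-dimethoxyphenyl)hept-3-en-5-ol, via alkenylzirconocene chloride 12 (not isolated), via alkenyl(methyl)zinc 13 (not isolated)
Conditions: 6 (1.5 equiv), Cp2Zr(H)Cl, CH2Cl2, rt; Me2Zn (in toluene), −65 °C; then 11, 0 °C; sat. aq. NaHCO3
Reagents that add atoms: none
Why: Hydrozirconation–transmetalation–carbonyl addition, in which syn addition of Zr–H puts the metal on the terminal alkyne carbon and fixes the E geometry, and the alkenylzinc formed by exchange with Me2Zn transfers the alkenyl group to aldehyde 11 to form C4–C5 and the racemic C5 carbinol.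

Step 9
Reactants: 14 racemic (E)-1-(4-benzyloxy-3-methoxyphenyl)-7-(4-benzyloxy-3,5-dimethoxyphenyl)hept-3-en-5-ol
Product: 15 (3S,4S,5S)-3,4-epoxy-1-(4-benzyloxy-3-methoxyphenyl)-7-(4-benzyloxy-3,5-dimethoxyphenyl)heptan-5-ol
Conditions: Ti(OiPr)4 (0.15 equiv), L-(+)-diisopropyl tartrate (0.20 equiv), t-BuOOH (0.5 equiv, anhydrous in isooctane), 4 Å MS, CH2Cl2, −20 °C
Reagents that add atoms: tert-butyl hydroperoxide, CC(C)(C)OO
Why: This is a Sharpless asymmetric epoxidation run as a kinetic resolution of a racemic secondary (E)-allylic alcohol: isopropoxide exchange puts the C5 alkoxide of 14 and the tert-butylperoxide on the same tetravalent titanium centre of the Ti–tartrate dimer, and the activated peroxide oxygen is passed to C3=C4 on the face that the C5–O bond reaches. The oxirane closes in a single concerted [2+1] oxygen-atom transfer that forms C3–O and C4–O together, so the E geometry is carried over as the trans ring. C3 and C4 are set by the L-(+)-tartrate, which for an E-allylic alcohol hands oxygen to the face that gives the (3S,4S) oxirane. C5 is not created but selected: in (5S)-14 the C6 chain points to the alkene face away from titanium and the small C5–H sits near the tartrate ester, whereas (5R)-14 would have to push its chain into that ester, so only the 5S alcohol is oxidised at a useful rate and it gives the erythro (4,5-anti) epoxy alcohol. The step therefore needs enantiomer selection at C5 and face selection at the alkene, and the substrate helps with both, because the alkene is E-disubstituted with unbranched CH2 groups on either side and has no cis substituent at C3. Keeping the oxidant at no more than half an equivalent should leave the (5R) alcohol untouched, and the benzyl ethers and electron-rich arenes are inert to Ti(OiPr)4/t-BuOOH at −20 °C.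

Step 10
Reactants: 15 (3S,4S,5S)-3,4-epoxy-1-(4-benzyloxy-3-methoxyphenyl)-7-(4-benzyloxy-3,5-dimethoxyphenyl)heptan-5-ol
Product: 16 (3S,5S)-1-(4-benzyloxy-3-methoxyphenyl)-7-(4-benzyloxy-3,5-dimethoxyphenyl)heptane-3,5-diol
Conditions: NaAlH2(OCH2CH2OCH3)2, THF, 0 °C to rt; aq. KNaC4H4O6 (Rochelle salt) work-up
Reagents that add atoms: none
Why: Directed hydride opening of a 2,3-epoxy alcohol, in which the C5 alkoxide binds aluminium and delivers hydride intramolecularly to the adjacent oxirane carbon C4 (SN2 at C4, C4–O broken), so C3–O keeps its S configuration, C4 becomes a methylene and the anti (3S,5S) 1,3-diol should result.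

Step 11
Reactants: 16 (3S,5S)-1-(4-benzyloxy-3-methoxyphenyl)-7-(4-benzyloxy-3,5-dimethoxyphenyl)heptane-3,5-diol
Product: 17 (3S,5S)-1-(4-hydroxy-3-methoxyphenyl)-7-(4-hydroxy-3,5-dimethoxyphenyl)heptane-3,5-diol
Conditions: H2 (1 atm), 10% Pd/C (palladium metal on carbon), EtOAc/MeOH, rt
Reagents that add atoms: none
Why: Catalytic hydrogenolysis of the two aryl benzyl ethers should free both phenols, and since neither carbinol is benzylic no C–O bond at C3 or C5 and no stereocentre is touched.

**Compound list**

1 | eugenol (4-allyl-2-methoxyphenol) | COc1cc(CC=C)ccc1O | starting material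
2 | 4-allyl-1-benzyloxy-2-methoxybenzene | COc1cc(CC=C)ccc1OCc1ccccc1 | intermediate
3 | 9-[3-(4-benzyloxy-3-methoxyphenyl)propyl]-9-borabicyclo[3.3.1]nonane | COc1cc(CCCB2C3CCCC2CCC3)ccc1OCc1ccccc1 | intermediate
4 | 3-(4-benzyloxy-3-methoxyphenyl)propan-1-ol | COc1cc(CCCO)ccc1OCc1ccccc1 | intermediate
5 | 3-(4-benzyloxy-3-methoxyphenyl)propanal | COc1cc(CCC=O)ccc1OCc1ccccc1 | intermediate
6 | 1-benzyloxy-4-(but-3-yn-1-yl)-2-methoxybenzene | COc1cc(CCC#C)ccc1OCc1ccccc1 | intermediate
7 | 4-allyl-2,6-dimethoxyphenol | COc1cc(CC=C)cc(OC)c1O | starting material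
8 | 5-allyl-2-benzyloxy-1,3-dimethoxybenzene | COc1cc(CC=C)cc(OC)c1OCc1ccccc1 | intermediate
9 | 9-[3-(4-benzyloxy-3,5-dimethoxyphenyl)propyl]-9-borabicyclo[3.3.1]nonane | COc1cc(CCCB2C3CCCC2CCC3)cc(OC)c1OCc1ccccc1 | intermediate
10 | 3-(4-benzyloxy-3,5-dimethoxyphenyl)propan-1-ol | COc1cc(CCCO)cc(OC)c1OCc1ccccc1 | intermediate
11 | 3-(4-benzyloxy-3,5-dimethoxyphenyl)propanal | COc1cc(CCC=O)cc(OC)c1OCc1ccccc1 | intermediate
12 | (E)-[4-(4-benzyloxy-3-methoxyphenyl)but-1-en-1-yl]zirconocene chloride (Cp rings drawn sigma-bonded) | COc1cc(CC/C=C/[Zr](Cl)(C2C=CC=C2)C2C=CC=C2)ccc1OCc1ccccc1 | intermediate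
13 | (E)-[4-(4-benzyloxy-3-methoxyphenyl)but-1-en-1-yl](methyl)zinc | COc1cc(CC/C=C/[Zn]C)ccc1OCc1ccccc1 | intermediate
14 | racemic (E)-1-(4-benzyloxy-3-methoxyphenyl)-7-(4-benzyloxy-3,5-dimethoxyphenyl)hept-3-en-5-ol | COc1cc(CC/C=C/C(O)CCc2cc(OC)c(OCc3ccccc3)c(OC)c2)ccc1OCc1ccccc1 | intermediate
15 | (3S,4S,5S)-3,4-epoxy-1-(4-benzyloxy-3-methoxyphenyl)-7-(4-benzyloxy-3,5-dimethoxyphenyl)heptan-5-ol | COc1cc(CC[C@@H]2O[C@H]2[C@@H](O)CCc2cc(OC)c(OCc3ccccc3)c(OC)c2)ccc1OCc1ccccc1 | intermediate
16 | (3S,5S)-1-(4-benzyloxy-3-methoxyphenyl)-7-(4-benzyloxy-3,5-dimethoxyphenyl)heptane-3,5-diol | COc1cc(CC[C@H](O)C[C@@H](O)CCc2cc(OC)c(OCc3ccccc3)c(OC)c2)ccc1OCc1ccccc1 | intermediate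
17 | (3S,5S)-1-(4-hydroxy-3-methoxyphenyl)-7-(4-hydroxy-3,5-dimethoxyphenyl)heptane-3,5-diol | COc1cc(CC[C@H](O)C[C@@H](O)CCc2cc(OC)c(O)c(OC)c2)ccc1O | target

**Step count and risks**

Total step count: 11. Longest linear sequence: 8 steps (steps 1–4, then 8–11); the second branch (steps 5–7) joins at step 8.

Steps most likely to fail, riskiest first:

1. Step 9. The catalyst may discriminate too weakly between the two enantiomers of 14, or the oxirane may be opened at titanium during a slow reaction, so that the stereochemical purity of the epoxy alcohol is eroded. The fallback takes the enantiomer selection out of the epoxidation. It sets out from 14 (the (5R) alcohol left behind in step 9 can be fed in at the same point). The alcohol would be oxidised with MnO2 in CH2Cl2 to (E)-1-(4-benzyloxy-3-methoxyphenyl)-7-(4-benzyloxy-3,5-dimethoxyphenyl)hept-3-en-5-one F1. A Corey–Bakshi–Shibata reduction with (R)-2-methyl-CBS-oxazaborolidine and catecholborane in toluene at −78 °C, in which the alkenyl arm should act as the larger group, is expected to give (5S,E)-1-(4-benzyloxy-3-methoxyphenyl)-7-(4-benzyloxy-3,5-dimethoxyphenyl)hept-3-en-5-ol F2. This single enantiomer would then be epoxidised with Ti(OiPr)4, L-(+)-diisopropyl tartrate and a full equivalent of t-BuOOH in the matched sense, and the route is rejoined at 15.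

2. Step 10. Hydride may attack C3 in competition with C4 if delivery from the C5 alkoxide is incomplete, which would put a 4,5-diol beside the wanted 3,5-diol. The fallback cleaves the C4–O bond by electron transfer instead of by hydride. It sets out from 15, which would be oxidised with Dess–Martin periodinane to (3S,4R)-3,4-epoxy-1-(4-benzyloxy-3-methoxyphenyl)-7-(4-benzyloxy-3,5-dimethoxyphenyl)heptan-5-one F3. SmI2 in THF/MeOH at −90 °C should break only the C4–O bond next to the ketone and give (3S)-1-(4-benzyloxy-3-methoxyphenyl)-7-(4-benzyloxy-3,5-dimethoxyphenyl)-3-hydroxyheptan-5-one F4. An Evans–Saksena reduction with Me4NBH(OAc)3 in MeCN/AcOH at −20 °C, with hydride delivered from the C3 hydroxyl, should then set C5 anti to C3, and the route is rejoined at 16.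

3. Step 8. Hydrozirconation may stall with partly hydrolysed Cp2Zr(H)Cl, or methyl transfer from zinc and enolisation of the aldehyde may compete with alkenyl transfer. The fallback forms C4–C5 at the alkyne oxidation level. It sets out from 6, which would be deprotonated with n-BuLi in THF at −78 °C and added to aldehyde 11 to give racemic 1-(4-benzyloxy-3-methoxyphenyl)-7-(4-benzyloxy-3,5-dimethoxyphenyl)hept-3-yn-5-ol F5. Alkoxide-directed trans-hydroalumination with NaAlH2(OCH2CH2OCH3)2 in THF at 0 °C to rt, followed by aqueous work-up, should then give the (E)-allylic alcohol, and the route is rejoined at 14.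

**Further compounds**

F1 | step 9 | (E)-1-(4-benzyloxy-3-methoxyphenyl)-7-(4-benzyloxy-3,5-dimethoxyphenyl)hept-3-en-5-one | COc1cc(CC/C=C/C(=O)CCc2cc(OC)c(OCc3ccccc3)c(OC)c2)ccc1OCc1ccccc1
F2 | step 9 | (5S,E)-1-(4-benzyloxy-3-methoxyphenyl)-7-(4-benzyloxy-3,5-dimethoxyphenyl)hept-3-en-5-ol | COc1cc(CC/C=C/[C@@H](O)CCc2cc(OC)c(OCc3ccccc3)c(OC)c2)ccc1OCc1ccccc1
F3 | step 10 | (3S,4R)-3,4-epoxy-1-(4-benzyloxy-3-methoxyphenyl)-7-(4-benzyloxy-3,5-dimethoxyphenyl)heptan-5-one | COc1cc(CC[C@@H]2O[C@H]2C(=O)CCc2cc(OC)c(OCc3ccccc3)c(OC)c2)ccc1OCc1ccccc1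
F4 | step 10 | (3S)-1-(4-benzyloxy-3-methoxyphenyl)-7-(4-benzyloxy-3,5-dimethoxyphenyl)-3-hydroxyheptan-5-one | COc1cc(CC[C@H](O)CC(=O)CCc2cc(OC)c(OCc3ccccc3)c(OC)c2)ccc1OCc1ccccc1
F5 | step 8 | racemic 1-(4-benzyloxy-3-methoxyphenyl)-7-(4-benzyloxy-3,5-dimethoxyphenyl)hept-3-yn-5-ol | COc1cc(CCC#CC(O)CCc2cc(OC)c(OCc3ccccc3)c(OC)c2)ccc1OCc1ccccc1
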